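The amber and green runs differ in their charge of protic impurity, 0.038 M against 0.086 M, a factor of 2.26. Take as the zero of your scale the case where this impurity leaves substrate loss untouched, so that the two curves coincide. At 30.0 h they read 52.2 % and 52.9 % of the charge, and each reading has a scatter of 1 percentage point. You can't tell them from that zero, so pool them.

| setting | amber | green | flask |
|---|---|---|---|
| substrate | 0.57 M | 0.57 M | 0.57 M |
| first nucleophile | 1.8 equiv | 1.8 equiv | 1.80 equiv |
| second nucleophile | 2 equiv | 2 equiv | 2.00 equiv |
| protic impurity | 0.038 M | 0.086 M | 0.0570 M |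
| remark | run made earlier | run made earlier |  |
| time |  |  | 30 h |

| run | time / h | substrate / % | solvolysis product / % | target / % | intermediate / % | other capture product / % |
|---|---|---|---|---|---|---|
| amber | 2.00 | 94.7 | 1.3 | 1.7 | 0.8 | 2.2 |
| amber | 6.00 | 87.3 | 2.3 | 2.5 | 0.3 | 8.3 |
| amber | 10.0 | 79.9 | 3.9 | 2.1 | 1.9 | 14.1 |
| amber | 15.0 | 72.7 | 4.1 | 2.2 | 0.6 | 19.2 |
| amber | 25.0 | 57.6 | 8.4 | 2.9 | 0 | 30.5 |
| amber | 30.0 | 52.2 | 6.8 | 6.4 | 0.2 | 34.1 |
| green | 2.00 | 95.1 | 0.4 | 0.3 | 0 | 3.0 |
| green | 6.00 | 88.3 | 2.7 | 0 | 0.6 | 8.6 |
| green | 10.0 | 79.4 | 3.1 | 0.4 | 0 | 15.1 |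
| green | 15.0 | 72.6 | 4.2 | 4.1 | 0 | 19.0 |
| green | 25.0 | 56.6 | 8.4 | 4.6 | 0 | 29.3 |
| green | 30.0 | 52.9 | 8.4 | 5.9 | 0 | 33.8 |

(standard deviation of a reading: 1 percentage point)



1. the largest share of what was charged as substrate, at 30 h belongs to (other capture product / intermediate / solvolysis product / target / substrate)
2. the largest share itself, whichever of these holds it, in percent of the substrate charged

The new flask's impurity, 0.0570 M, lies between the two. If substrate is lost by a first-order step, the same fraction goes in each equal time, and one number describes the loss:

k = ln(charge / substrate left) / time = 0.0214 h⁻¹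

half-life = ln(2) / k = 32.3 h

Call 32.3 h the substrate half-life: the time in which the fraction of the charge left is halved. Test it on readings that did not make it. It gives 72.5 % at 15.0 h, and the runs read 72.7 % and 72.6 %.

For the flask, my own reckoning is:

fraction left at 30 h = 52.6 %

The flask's time is shorter than the half-life. So substrate keeps more than half of the charge, and the other species share the remaining 47.4 %, so none of them can exceed it.

The forecast names substrate at 52.4 %, close to my figure but not the same, on the ground that “its impurity level lies between those of the two runs”.

The flask gives substrate at 51.7 %, 0.90 points below the reckoning, and other capture product follows at 34.1 %.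

    first nucleophile + intermediate → target (k = 14.0 M⁻¹ h⁻¹)
    second nucleophile + protic impurity → quenched reagent (k = 0.640 M⁻¹ h⁻¹)
    substrate → intermediate (k = 0.0220 h⁻¹)
    second nucleophile + intermediate → other capture product (k = 98.0 M⁻¹ h⁻¹)
    intermediate → solvolysis product (k = 26.0 h⁻¹)

Substrate leads this flask because the time given is 0.929 of a half-life, just inside the first one. The flask holds 51.7 % substrate then. Left ten times as long, the half-life predicts 0.161 %, and the flask keeps 0.136 %.

At 3.0 d, past the half-life, the same reckoning gives 21.3 % for the neighbouring flask, so the bound on the other species no longer applies. That flask holds 20.5 % substrate, and other capture product leads with 55.0 %.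

(All runs come from a simulation with constants of no real substance; the scatter is artificial.)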